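**Retrosynthetic overview**
- The target comes from its bis-MOM ether; the 12-membered lactone is the only ring built, and it is closed last, at the ester C–O bond, by macrolactonisation of a seco acid (rings A and B are bought as arenes).
- The Z-styrene of the seco acid comes from semihydrogenation of an aryl alkyne, made by Sonogashira coupling of a ring A/ring B diaryl ether bromide with a C9 alkyne.
- The alkyne comes (ozonolysis, then one-carbon homologation) from syn-(3S,4S)-3-(methoxymethoxy)non-1-en-4-ol, whose C3–C4 bond and both stereocentres are made by Brown asymmetric (Z)-γ-alkoxyallylboration of hexanal.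
- The diaryl ether comes from Chan–Lam coupling of 2-bromo-3-hydroxy-6-methoxybenzaldehyde (ortho-lithiation/formylation of silylated 2-bromo-4-methoxyphenol) with the ring A boronic acid, then a methyl-to-MOM exchange.

Assumption: the SMILES is read as drawn, i.e. both carbinol carbons S (a syn-diol) and a Z-olefin.

**Part A – the diol/alkyne fragment**

Step 1
Reactants: 1 allyl alcohol
Product: 2 allyl methoxymethyl ether
Conditions: MOMCl, iPr2NEt, CH2Cl2, 0 °C → rt; distil
Reagents that add atoms: chloromethyl methyl ether (MOMCl), COCCl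
Why: Williamson-type O-alkylation of the primary alcohol by the reactive α-chloro ether (MOM protection) gives the allyl ether whose oxygen later directs lithiation and fixes the Z-enol ether geometry.

Step 2
Reactants: 2 allyl methoxymethyl ether; 3 (+)-B-methoxydiisopinocampheylborane; 4 hexanal
Product: 9 (3S,4S)-3-(methoxymethoxy)non-1-en-4-ol, via allyllithium 5 (not isolated), via borate complex 6 (not isolated), via allylborane 7 (not isolated), via borinate ester 8 (not isolated)
Conditions: sec-BuLi, THF, −78 °C; 3, −78 °C; BF3·OEt2, −78 °C; 4, −78 °C, 3 h → rt; NaOH, H2O2, rt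
Reagents that add atoms: none
Why: Brown asymmetric alkoxyallylboration, a carbonyl allylation joining the two fragments at C3–C4: lithiation of 2 gives the oxygen-chelated Z-allyllithium 5, boron trapping and BF3-induced loss of methoxide give Z-γ-alkoxyallylborane 7, and its addition to hexanal through a closed chair transition state turns the Z geometry into the syn relationship while the isopinocampheyl groups from (−)-α-pinene steer attack to the re face of the aldehyde, so C3 and C4 are both set as S.

Step 3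
Reactants: 9 (3S,4S)-3-(methoxymethoxy)non-1-en-4-ol
Product: 10 tert-butyl{[(3S,4S)-3-(methoxymethoxy)non-1-en-4-yl]oxy}dimethylsilane
Conditions: TBSCl, imidazole, DMAP (cat.), DMF, rt → 40 °C
Reagents that add atoms: tert-butyldimethylsilyl chloride (TBSCl), CC(C)(C)[Si](C)(C)Cl
Why: Silylation of the secondary alcohol (TBS ether formation) masks the future lactone oxygen through the following steps, and the MOM ether is untouched under imidazole buffering.

Step 4
Reactants: 10 tert-butyl{[(3S,4S)-3-(methoxymethoxy)non-1-en-4-yl]oxy}dimethylsilane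
Product: 12 (2R,3S)-3-(tert-butyldimethylsilyloxy)-2-(methoxymethoxy)octanal, via ozonide 11 (not isolated)
Conditions: O3, CH2Cl2, −78 °C; then PPh3, −78 °C → rt
Reagents that add atoms: ozone, [O-][O+]=O
Why: Ozonolysis of the terminal alkene (Criegee mechanism) and reductive cleavage of ozonide 11 by PPh3 give the α-alkoxy aldehyde under neutral conditions, so the adjacent stereocentre is not epimerised (the descriptor changes from S to R only because of ligand priorities).

Step 5
Reactants: 12 (2R,3S)-3-(tert-butyldimethylsilyloxy)-2-(methoxymethoxy)octanal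
Product: 14 tert-butyl{[(3S,4S)-3-(methoxymethoxy)non-1-yn-4-yl]oxy}dimethylsilane, via diazoalkene 13 (not isolated)
Conditions: dimethyl (1-diazo-2-oxopropyl)phosphonate, K2CO3, MeOH, 0 °C → rt
Reagents that add atoms: dimethyl (1-diazo-2-oxopropyl)phosphonate, CC(=O)C(=[N+]=[N-])P(=O)(OC)OC
Why: Seyferth–Gilbert homologation in the Ohira–Bestmann variant: the diazophosphonate anion olefinates the aldehyde to diazoalkene 13, which loses nitrogen with a 1,2-hydride shift to the terminal alkyne, and the mild K2CO3/MeOH medium leaves the α-alkoxy centre and the silyl ether intact.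

**Part B – the ring A/ring B diaryl ether bromide**

Step 6
Reactants: 15 2-bromo-4-methoxyphenol
Product: 16 (2-bromo-4-methoxyphenoxy)(tert-butyl)dimethylsilane
Conditions: TBSCl, imidazole, DMF, rt
Reagents that add atoms: tert-butyldimethylsilyl chloride (TBSCl), CC(C)(C)[Si](C)(C)Cl
Why: Silylation of the phenol removes the acidic proton before the lithium amide step, and the bulky silyloxy group is a poor directing group that does not compete in the metalation.

Step 7
Reactants: 16 (2-bromo-4-methoxyphenoxy)(tert-butyl)dimethylsilane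
Product: 19 2-bromo-3-(tert-butyldimethylsilyloxy)-6-methoxybenzaldehyde, via aryllithium 17 (not isolated), via hemiaminal alkoxide 18 (not isolated)
Conditions: LiN(iPr)2, THF, −78 °C, 1 h; DMF, −78 °C; then AcOH, −78 °C → rt
Reagents that add atoms: N,N-dimethylformamide, CN(C)C=O
Why: Directed ortho-metalation followed by formylation: the ring C–H flanked by bromine and methoxy is by far the most acidic, the amide base removes it at −78 °C without bromine–lithium exchange or aryne formation, and aryllithium 17 adds to DMF to give alkoxide 18, which collapses to the aldehyde on quench.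

Step 8
Reactants: 19 2-bromo-3-(tert-butyldimethylsilyloxy)-6-methoxybenzaldehyde
Product: 20 2-bromo-3-hydroxy-6-methoxybenzaldehyde
Conditions: Bu4NF, AcOH, THF, 0 °C
Reagents that add atoms: none
Why: Fluoride-mediated desilylation is fast for an aryl silyl ether, and the acetic acid buffer keeps the liberated phenoxide from reacting with the ortho-bromo aldehyde.

Step 9
Reactants: 20 2-bromo-3-hydroxy-6-methoxybenzaldehyde; 21 [3-(methoxycarbonyl)-4-methylphenyl]boronic acid
Product: 22 methyl 5-(2-bromo-3-formyl-4-methoxyphenoxy)-2-methylbenzoate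
Conditions: Cu(OAc)2 (1 equiv, reoxidised by air), pyridine, 4 Å MS, CH2Cl2, air, rt
Reagents that add atoms: none
Why: Chan–Lam–Evans oxidative C–O coupling of a phenol with an arylboronic acid runs at room temperature, tolerates ortho-halophenols, aldehydes and esters, and leaves the aryl bromide needed later untouched.

Step 10
Reactants: 22 methyl 5-(2-bromo-3-formyl-4-methoxyphenoxy)-2-methylbenzoate
Product: 24 methyl 5-(2-bromo-3-formyl-4-hydroxyphenoxy)-2-methylbenzoate, via dichloroboryl ether 23 (not isolated)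
Conditions: BCl3, CH2Cl2, −78 → 0 °C; then H2O
Reagents that add atoms: none
Why: Chelation-controlled Lewis acid demethylation: BCl3 binds the aldehyde oxygen and the ortho methoxy oxygen in a six-membered chelate, so only this methyl ether is cleaved by chloride while the ester and the diaryl ether survive.

Step 11
Reactants: 24 methyl 5-(2-bromo-3-formyl-4-hydroxyphenoxy)-2-methylbenzoate
Product: 25 methyl 5-[2-bromo-3-formyl-4-(methoxymethoxy)phenoxy]-2-methylbenzoate
Conditions: MOMCl, iPr2NEt, CH2Cl2, 0 °C → reflux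
Reagents that add atoms: chloromethyl methyl ether (MOMCl), COCCl
Why: O-alkylation of the phenol (MOM protection) gives an acetal that survives coupling, hydrogenation, saponification and lactonisation and is removed together with the aliphatic MOM group at the end.

**Part C – union, ring closure and deprotection**

Step 12
Reactants: 25 methyl 5-[2-bromo-3-formyl-4-(methoxymethoxy)phenoxy]-2-methylbenzoate; 14 tert-butyl{[(3S,4S)-3-(methoxymethoxy)non-1-yn-4-yl]oxy}dimethylsilane
Product: 26 methyl 5-{2-[(3S,4S)-4-(tert-butyldimethylsilyloxy)-3-(methoxymethoxy)non-1-yn-1-yl]-3-formyl-4-(methoxymethoxy)phenoxy}-2-methylbenzoate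
Conditions: Pd(PPh3)2Cl2 (5 mol %), CuI (10 mol %), Et3N, DMF (degassed), 70 °C
Reagents that add atoms: none
Why: Sonogashira coupling of the terminal alkyne with the aryl bromide, whose oxidative addition to zerovalent palladium is accelerated by the ortho formyl group, forms the aryl–alkyne bond without touching either stereocentre.

Step 13
Reactants: 26 the aryl alkyne
Product: 27 methyl 5-{2-[(1Z,3S,4S)-4-(tert-butyldimethylsilyloxy)-3-(methoxymethoxy)non-1-en-1-yl]-3-formyl-4-(methoxymethoxy)phenoxy}-2-methylbenzoate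
Conditions: H2 (1 atm), Pd/CaCO3 poisoned with Pb(OAc)2, quinoline, EtOAc, rt
Reagents that add atoms: none
Why: Lindlar semihydrogenation delivers both hydrogens to one face of the alkyne on the poisoned palladium surface and stops at the alkene, so the Z-olefin is set stereospecifically while the aldehyde and the ethers are not reduced.

Step 14
Reactants: 27 the Z-alkene silyl ether
Product: 28 methyl 5-{3-formyl-2-[(1Z,3S,4S)-4-hydroxy-3-(methoxymethoxy)non-1-en-1-yl]-4-(methoxymethoxy)phenoxy}-2-methylbenzoate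
Conditions: Bu4NF, AcOH, THF, rt → 40 °C
Reagents that add atoms: none
Why: Buffered fluoride desilylation frees the C4 hydroxyl without affecting the MOM acetals, the aldehyde or the ester.

Step 15
Reactants: 28 the hydroxy ester
Product: 30 5-{3-formyl-2-[(1Z,3S,4S)-4-hydroxy-3-(methoxymethoxy)non-1-en-1-yl]-4-(methoxymethoxy)phenoxy}-2-methylbenzoic acid, via lithium carboxylate 29 (not isolated)
Conditions: LiOH, THF/MeOH/H2O, 40 °C; then 0.5 M HCl to pH 4, 0 °C
Reagents that add atoms: lithium hydroxide, [Li+].[OH-]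
Why: Saponification of the methyl benzoate by hydroxide gives the seco acid after careful acidification, the aldehyde having no α-hydrogen and the acetals being base-stable.

Step 16
Reactants: 30 the seco acid
Product: 32 bis-MOM macrolactone (the target with both hydroxyls as methoxymethyl ethers), via mixed anhydride 31 (not isolated)
Conditions: 2,4,6-Cl3C6H2COCl, Et3N, THF, rt; then slow addition to DMAP, toluene (1 mM), 80 °C
Reagents that add atoms: none
Why: Yamaguchi macrolactonisation: DMAP attacks the less hindered aroyl carbonyl of mixed anhydride 31 and the C4 hydroxyl, held close by the Z-olefin and the ortho-diaryl ether turn, closes the 12-membered ring under high dilution with retention at C4 because only the acyl C–O bond is formed.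

Step 17
Reactants: 32 bis-MOM macrolactone
Product: 34 target CNP0238900.1, via bromomethyl ether 33 (not isolated)
Conditions: Me2BBr, CH2Cl2, −78 °C; then sat. aq. NaHCO3/THF, rt
Reagents that add atoms: none
Why: Lewis acid acetal cleavage: Me2BBr converts both MOM ethers into bromomethyl ethers at −78 °C, which hydrolyse on bicarbonate work-up, conditions that spare the lactone, the Z-styrene, the aldehyde and both stereocentres.

**Compound list**

1 | allyl alcohol (prop-2-en-1-ol) | C=CCO | starting material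
2 | allyl methoxymethyl ether, 3-(methoxymethoxy)prop-1-ene | C=CCOCOC | intermediate
3 | (+)-B-methoxydiisopinocampheylborane, methoxybis[(1S,2R,3S,5S)-2,6,6-trimethylbicyclo[3.1.1]hept-3-yl]borane, the enantiomer made from (−)-α-pinene | COB([C@H]1C[C@H]2C[C@@H]([C@@H]1C)C2(C)C)[C@H]1C[C@H]2C[C@@H]([C@@H]1C)C2(C)C | starting material
4 | hexanal | CCCCCC=O | starting material
5 | [(2Z)-3-(methoxymethoxy)prop-2-en-1-yl]lithium (formed in the flask) | [Li]C/C=C\OCOC | intermediate
6 | lithium methoxy[(2Z)-3-(methoxymethoxy)prop-2-en-1-yl]bis(isopinocampheyl)borate, isopinocampheyl groups as in 3 (formed in the flask) | [Li+].CO[B-](C/C=C\OCOC)([C@H]1C[C@H]2C[C@@H]([C@@H]1C)C2(C)C)[C@H]1C[C@H]2C[C@@H]([C@@H]1C)C2(C)C | intermediate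
7 | [(2Z)-3-(methoxymethoxy)prop-2-en-1-yl]bis(isopinocampheyl)borane (formed in the flask) | COCO/C=C\CB([C@H]1C[C@H]2C[C@@H]([C@@H]1C)C2(C)C)[C@H]1C[C@H]2C[C@@H]([C@@H]1C)C2(C)C | intermediate
8 | (3S,4S)-3-(methoxymethoxy)non-1-en-4-yl bis(isopinocampheyl)borinate (formed in the flask) | CCCCC[C@H](OB([C@H]1C[C@H]2C[C@@H]([C@@H]1C)C2(C)C)[C@H]1C[C@H]2C[C@@H]([C@@H]1C)C2(C)C)[C@@H](OCOC)C=C | intermediate
9 | (3S,4S)-3-(methoxymethoxy)non-1-en-4-ol | CCCCC[C@H](O)[C@@H](OCOC)C=C | intermediate
10 | tert-butyl{[(3S,4S)-3-(methoxymethoxy)non-1-en-4-yl]oxy}dimethylsilane | CCCCC[C@H](O[Si](C)(C)C(C)(C)C)[C@@H](OCOC)C=C | intermediate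
11 | 3-[(1R,2S)-2-(tert-butyldimethylsilyloxy)-1-(methoxymethoxy)heptyl]-1,2,4-trioxolane, secondary ozonide, epimers at the ring carbon (formed in the flask) | CCCCC[C@H](O[Si](C)(C)C(C)(C)C)[C@@H](OCOC)C1OCOO1 | intermediate
12 | (2R,3S)-3-(tert-butyldimethylsilyloxy)-2-(methoxymethoxy)octanal | CCCCC[C@H](O[Si](C)(C)C(C)(C)C)[C@@H](OCOC)C=O | intermediate
13 | tert-butyl{[(3S,4S)-1-diazo-3-(methoxymethoxy)non-1-en-4-yl]oxy}dimethylsilane (formed in the flask) | CCCCC[C@H](O[Si](C)(C)C(C)(C)C)[C@@H](OCOC)C=C=[N+]=[N-] | intermediate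
14 | tert-butyl{[(3S,4S)-3-(methoxymethoxy)non-1-yn-4-yl]oxy}dimethylsilane | CCCCC[C@H](O[Si](C)(C)C(C)(C)C)[C@@H](OCOC)C#C | intermediate
15 | 2-bromo-4-methoxyphenol | COc1ccc(O)c(Br)c1 | starting material
16 | (2-bromo-4-methoxyphenoxy)(tert-butyl)dimethylsilane | COc1ccc(O[Si](C)(C)C(C)(C)C)c(Br)c1 | intermediate
17 | [2-bromo-3-(tert-butyldimethylsilyloxy)-6-methoxyphenyl]lithium (formed in the flask) | COc1ccc(O[Si](C)(C)C(C)(C)C)c(Br)c1[Li] | intermediate
18 | lithium [2-bromo-3-(tert-butyldimethylsilyloxy)-6-methoxyphenyl](dimethylamino)methanolate (formed in the flask) | COc1ccc(O[Si](C)(C)C(C)(C)C)c(Br)c1C(O[Li])N(C)C | intermediate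
19 | 2-bromo-3-(tert-butyldimethylsilyloxy)-6-methoxybenzaldehyde | COc1ccc(O[Si](C)(C)C(C)(C)C)c(Br)c1C=O | intermediate
20 | 2-bromo-3-hydroxy-6-methoxybenzaldehyde | COc1ccc(O)c(Br)c1C=O | intermediate
21 | [3-(methoxycarbonyl)-4-methylphenyl]boronic acid | COC(=O)c1cc(B(O)O)ccc1C | starting material
22 | methyl 5-(2-bromo-3-formyl-4-methoxyphenoxy)-2-methylbenzoate | COC(=O)c1cc(Oc2ccc(OC)c(C=O)c2Br)ccc1C | intermediate
23 | methyl 5-{2-bromo-4-[(dichloroboranyl)oxy]-3-formylphenoxy}-2-methylbenzoate (formed in the flask) | COC(=O)c1cc(Oc2ccc(OB(Cl)Cl)c(C=O)c2Br)ccc1C | intermediate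
24 | methyl 5-(2-bromo-3-formyl-4-hydroxyphenoxy)-2-methylbenzoate | COC(=O)c1cc(Oc2ccc(O)c(C=O)c2Br)ccc1C | intermediate
25 | methyl 5-[2-bromo-3-formyl-4-(methoxymethoxy)phenoxy]-2-methylbenzoate | COC(=O)c1cc(Oc2ccc(OCOC)c(C=O)c2Br)ccc1C | intermediate
26 | methyl 5-{2-[(3S,4S)-4-(tert-butyldimethylsilyloxy)-3-(methoxymethoxy)non-1-yn-1-yl]-3-formyl-4-(methoxymethoxy)phenoxy}-2-methylbenzoate | CCCCC[C@H](O[Si](C)(C)C(C)(C)C)[C@@H](OCOC)C#Cc1c(Oc2ccc(C)c(C(=O)OC)c2)ccc(OCOC)c1C=O | intermediate
27 | methyl 5-{2-[(1Z,3S,4S)-4-(tert-butyldimethylsilyloxy)-3-(methoxymethoxy)non-1-en-1-yl]-3-formyl-4-(methoxymethoxy)phenoxy}-2-methylbenzoate | CCCCC[C@H](O[Si](C)(C)C(C)(C)C)[C@@H](OCOC)/C=C\c1c(Oc2ccc(C)c(C(=O)OC)c2)ccc(OCOC)c1C=O | intermediate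
28 | methyl 5-{3-formyl-2-[(1Z,3S,4S)-4-hydroxy-3-(methoxymethoxy)non-1-en-1-yl]-4-(methoxymethoxy)phenoxy}-2-methylbenzoate | CCCCC[C@H](O)[C@@H](OCOC)/C=C\c1c(Oc2ccc(C)c(C(=O)OC)c2)ccc(OCOC)c1C=O | intermediate
29 | lithium 5-{3-formyl-2-[(1Z,3S,4S)-4-hydroxy-3-(methoxymethoxy)non-1-en-1-yl]-4-(methoxymethoxy)phenoxy}-2-methylbenzoate (formed in the flask) | [Li+].CCCCC[C@H](O)[C@@H](OCOC)/C=C\c1c(Oc2ccc(C)c(C(=O)[O-])c2)ccc(OCOC)c1C=O | intermediate
30 | 5-{3-formyl-2-[(1Z,3S,4S)-4-hydroxy-3-(methoxymethoxy)non-1-en-1-yl]-4-(methoxymethoxy)phenoxy}-2-methylbenzoic acid (seco acid) | CCCCC[C@H](O)[C@@H](OCOC)/C=C\c1c(Oc2ccc(C)c(C(=O)O)c2)ccc(OCOC)c1C=O | intermediate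
31 | mixed anhydride of seco acid 30 with 2,4,6-trichlorobenzoic acid (formed in the flask) | CCCCC[C@H](O)[C@@H](OCOC)/C=C\c1c(Oc2ccc(C)c(C(=O)OC(=O)c3c(Cl)cc(Cl)cc3Cl)c2)ccc(OCOC)c1C=O | intermediate
32 | bis-MOM macrolactone: the 12-membered lactone of the target with the phenol and the allylic alcohol as methoxymethyl ethers, (S) at both carbinol carbons, Z-olefin | CCCCC[C@@H]1OC(=O)c2cc(ccc2C)Oc2ccc(OCOC)c(C=O)c2/C=C\[C@@H]1OCOC | intermediate
33 | bis(bromomethyl) ether of the target: as 32 with each OCH2OCH3 replaced by OCH2Br (formed in the flask) | CCCCC[C@@H]1OC(=O)c2cc(ccc2C)Oc2ccc(OCBr)c(C=O)c2/C=C\[C@@H]1OCBr | intermediate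
34 | CNP0238900.1: 12-membered benzoate lactone bridged by a diaryl ether, ring A 2-methyl-5-aryloxybenzoate, ring B 2-hydroxy-5-aryloxy-6-alkenylbenzaldehyde, (S)-pentyl carbinol ester, (S)-allylic alcohol, Z-olefin | CCCCC[C@@H]1OC(=O)c2cc(ccc2C)Oc2ccc(O)c(C=O)c2/C=C\[C@@H]1O | target

**Step count**

Total: 17 steps. Longest linear sequence: 12 steps (15 → 34 through steps 6–17); the side branch 1 → 14 is 5 steps.

**The three steps most likely to fail, each with a fallback**

Step 16 (macrolactonisation). Acyl activation of an ortho-substituted benzoic acid and closure of a rigid 12-membered ring onto a hindered secondary alcohol may give oligomers. The fallback activates the alcohol instead of the acid and sets out from hydroxy ester 28. Mitsunobu esterification with 4-nitrobenzoic acid (PPh3, DIAD, toluene, 0 °C → rt) inverts C4 and gives methyl 5-{3-formyl-4-(methoxymethoxy)-2-[(1Z,3S,4R)-3-(methoxymethoxy)-4-(4-nitrobenzoyloxy)non-1-en-1-yl]phenoxy}-2-methylbenzoate F4. LiOH in THF/MeOH/H2O then cleaves both esters to 5-{3-formyl-2-[(1Z,3S,4R)-4-hydroxy-3-(methoxymethoxy)non-1-en-1-yl]-4-(methoxymethoxy)phenoxy}-2-methylbenzoic acid F5. A Mitsunobu macrolactonisation (PPh3, DIAD, toluene, 2 mM, rt) closes the ring with a second inversion at C4 and comes back to the route at macrolactone 32.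

Step 9 (Chan–Lam coupling). The ortho-bromophenol 20 is electron-poor and flanked by bromine, so the copper-mediated coupling may stall or give protodeboronation. The fallback is a metal-free arylation that sets out from phenol 20. Commercial methyl 5-iodo-2-methylbenzoate is oxidised with mCPBA/TsOH·H2O in MeCN and trapped with 1,3,5-trimethoxybenzene to give [3-(methoxycarbonyl)-4-methylphenyl](2,4,6-trimethoxyphenyl)iodonium 4-methylbenzenesulfonate F1. Phenol 20 with K2CO3 in MeCN at 50 °C is arylated by this salt on the ester-bearing ring (the trimethoxyphenyl group acts as the non-transferred ligand), and the sequence comes back to the route at diaryl ether 22.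

Step 12 (Sonogashira coupling). The bromide of 25 sits between two ortho substituents, and alkyne homocoupling or cyclisation of the ortho-alkynyl benzaldehyde can compete. The fallback builds the Z-olefin directly, bypassing steps 5, 12 and 13, and sets out from aldehyde 12 and bromide 25.
- Stork–Zhao olefination of 12 ([Ph3PCH2I]I, NaN(SiMe3)2, THF/DMPU, −78 °C) gives tert-butyl{[(1Z,3S,4S)-1-iodo-3-(methoxymethoxy)non-1-en-4-yl]oxy}dimethylsilane F2.
- Miyaura borylation of 25 (B2pin2, Pd(dppf)Cl2, KOAc, dioxane, 90 °C) gives methyl 5-[3-formyl-4-(methoxymethoxy)-2-(4,4,5,5-tetramethyl-1,3,2-dioxaborolan-2-yl)phenoxy]-2-methylbenzoate F3.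
- Suzuki–Miyaura coupling of the two (Pd(dppf)Cl2, Cs2CO3, DMF/H2O, 50 °C) proceeds with retention of the olefin geometry and comes back to the route at Z-alkene 27.

**Further compounds**

F1 | step 9 | [3-(methoxycarbonyl)-4-methylphenyl](2,4,6-trimethoxyphenyl)iodonium 4-methylbenzenesulfonate | COC(=O)c1cc([I+]c2c(OC)cc(OC)cc2OC)ccc1C.Cc1ccc(cc1)S(=O)(=O)[O-]
F2 | step 12 | tert-butyl{[(1Z,3S,4S)-1-iodo-3-(methoxymethoxy)non-1-en-4-yl]oxy}dimethylsilane | CCCCC[C@H](O[Si](C)(C)C(C)(C)C)[C@@H](OCOC)/C=C\I
F3 | step 12 | methyl 5-[3-formyl-4-(methoxymethoxy)-2-(4,4,5,5-tetramethyl-1,3,2-dioxaborolan-2-yl)phenoxy]-2-methylbenzoate | COC(=O)c1cc(Oc2ccc(OCOC)c(C=O)c2B2OC(C)(C)C(C)(C)O2)ccc1C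
F4 | step 16 | methyl 5-{3-formyl-4-(methoxymethoxy)-2-[(1Z,3S,4R)-3-(methoxymethoxy)-4-(4-nitrobenzoyloxy)non-1-en-1-yl]phenoxy}-2-methylbenzoate | CCCCC[C@@H](OC(=O)c1ccc(cc1)[N+](=O)[O-])[C@@H](OCOC)/C=C\c1c(Oc2ccc(C)c(C(=O)OC)c2)ccc(OCOC)c1C=O
F5 | step 16 | 5-{3-formyl-2-[(1Z,3S,4R)-4-hydroxy-3-(methoxymethoxy)non-1-en-1-yl]-4-(methoxymethoxy)phenoxy}-2-methylbenzoic acid | CCCCC[C@@H](O)[C@@H](OCOC)/C=C\c1c(Oc2ccc(C)c(C(=O)O)c2)ccc(OCOC)c1C=O
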